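**Retrosynthetic overview**

1. Feature: in the γ-lactone (O1, C2=O, C3, C4, C5), ring carbon C4 carries two one-carbon oxygenated arms, the ring methylene C5H2–O1 and the exocyclic carbinol carbon C7'. Without the aryl group on C7' both arms are CH2–O, so C4 is the prochiral centre of a 2-substituted propane-1,3-diol, and an oxetane is that diol in strained, masked form.
2. C7'–aryl bond and C7' configuration: aryl Grignard addition to the C4 aldehyde, then oxidation and CBS reduction of the aryl ketone; the phenol is freed last by hydrogenolysis.
3. O1–C5 bond and C4 configuration: acid-promoted opening of the oxetane by the C2 carboxyl group of a 2-(oxetan-3-yl)propanoic acid, which closes the lactone trans and releases the second arm as CH2OH.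
4. C3–benzyl bond and C3 configuration: Evans alkylation of an N-(oxetan-3-ylacetyl)oxazolidinone, made from oxetan-3-one by Wittig olefination, hydrogenation, saponification and N-acylation.
5. Ring order: the oxetane is bought, the γ-lactone is the only ring that is made (step 8), and both arenes are brought in intact.

Key step: step 8

Remark: lactone numbering (O1, C2, C3, C4, C5; carbinol carbon C7') is used for all lactones, and 4-benzyloxy-3-methoxybenzyl alcohol 9 is taken to be a catalogue compound.

**Route**

Step 1
Reactants: 1 oxetan-3-one; 2 ethyl (triphenylphosphoranylidene)acetate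
Product: 3 ethyl 2-(oxetan-3-ylidene)acetate
Conditions: CH2Cl2, 0 °C to rt
Reagents that add atoms: none
Why: Wittig olefination: the strained, unhindered carbonyl group of oxetan-3-one should react with the stabilised ylide at room temperature, and the symmetric ketone raises no question of alkene geometry or stereocentre.

Step 2
Reactants: 3 ethyl 2-(oxetan-3-ylidene)acetate
Product: 4 ethyl 2-(oxetan-3-yl)acetate
Conditions: H2 (1 atm), Pd/C (palladium on carbon), EtOAc, rt
Reagents that add atoms: none
Why: Catalytic hydrogenation of the electron-poor exocyclic alkene on palladium should be fast under neutral conditions that leave the oxetane C–O bonds intact, and the new C–H carbon of the oxetane lies on a mirror plane, so no stereocentre arises.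

Step 3
Reactants: 4 ethyl 2-(oxetan-3-yl)acetate
Product: 5 lithium 2-(oxetan-3-yl)acetate
Conditions: LiOH·H2O (1.0 equiv), THF/H2O, 0 °C to rt; evaporate and dry, no acidification
Reagents that add atoms: lithium hydroxide, [Li+].[OH-]
Why: Ester saponification with one equivalent of LiOH should stop at the carboxylate, which is isolated as the lithium salt because the free oxetanylacetic acid tends to isomerise to a hydroxy lactone on standing.

Step 4
Reactants: 5 lithium 2-(oxetan-3-yl)acetate; 6 (R)-4-benzyloxazolidin-2-one
Product: 8 (R)-4-benzyl-3-[2-(oxetan-3-yl)acetyl]oxazolidin-2-one, via pivalic mixed anhydride 7 (not isolated)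
Conditions: PivCl, Et3N, THF, −20 to 0 °C; then LiCl, 6, rt
Reagents that add atoms: none
Why: Mixed-anhydride N-acylation of an oxazolidinone (PivCl, Et3N, LiCl variant): the carboxylate is turned into the pivalic mixed anhydride 7, which the LiCl-activated oxazolidinone attacks at the less hindered acyl carbon, and the medium stays basic so that the oxetane is never exposed to acid.

Step 5
Reactants: 9 (4-benzyloxy-3-methoxyphenyl)methanol
Product: 10 4-benzyloxy-3-methoxybenzyl bromide
Conditions: PBr3 (0.4 equiv), Et2O, 0 °C; used directly
Reagents that add atoms: phosphorus tribromide, BrP(Br)Br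
Why: Conversion of a benzylic alcohol to the bromide with PBr3 by substitution at the activated benzylic carbon should be clean at 0 °C, and the labile electron-rich bromide is used without storage.

Step 6
Reactants: 8 (R)-4-benzyl-3-[2-(oxetan-3-yl)acetyl]oxazolidin-2-one; 10 4-benzyloxy-3-methoxybenzyl bromide
Product: 12 (R)-4-benzyl-3-[(2R)-3-[4-(benzyloxy)-3-methoxyphenyl]-2-(oxetan-3-yl)propanoyl]oxazolidin-2-one, via sodium Z-enolate 11 (not isolated)
Conditions: NaN(SiMe3)2, THF, −78 °C; then 10, −78 to −40 °C
Reagents that add atoms: none
Why: Evans asymmetric alkylation: the chelated sodium Z-enolate 11 is shielded on one face by the benzyl group at C4 of the auxiliary, the benzylic bromide enters from the opposite face, and with the (R)-auxiliary this sets the new centre (the later lactone C3) as R, while the unactivated oxetane should not react with the enolate at −78 °C.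

Step 7
Reactants: 12 (R)-4-benzyl-3-[(2R)-3-[4-(benzyloxy)-3-methoxyphenyl]-2-(oxetan-3-yl)propanoyl]oxazolidin-2-one
Product: 14 (R)-3-[4-(benzyloxy)-3-methoxyphenyl]-2-(oxetan-3-yl)propanoic acid, via peroxy acid 13 (not isolated)
Conditions: LiOH·H2O, 30% H2O2, THF/H2O, 0 °C; aq. Na2SO3; wash basic phase with CH2Cl2 (auxiliary); cold aq. NaHSO4 to pH 4, EtOAc extraction, concentrate below 25 °C, use at once
Reagents that add atoms: hydrogen peroxide, OO
Why: Hydroperoxide cleavage of the N-acyl oxazolidinone: LiOOH attacks the exocyclic carbonyl group selectively even next to a branched α-carbon and does not epimerise it, the peroxy acid 13 is reduced by sulfite, and the acid is set free from its salt only at the end, cold, to be used at once.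

Step 8
Reactants: 14 (R)-3-[4-(benzyloxy)-3-methoxyphenyl]-2-(oxetan-3-yl)propanoic acid
Product: 16 (3R,4S)-3-[4-(benzyloxy)-3-methoxybenzyl]-4-(hydroxymethyl)dihydrofuran-2(3H)-one, via cis-lactone 15 (not isolated)
Conditions: CSA (0.1 equiv), toluene (0.02 M), rt, then 60 °C until the cis/trans composition no longer changes
Reagents that add atoms: none
Why: CSA protonates the oxetane oxygen, which makes both ring CH2–O bonds electrophilic, and the carboxyl oxygen on C2 displaces the oxetane oxygen at one CH2 in an intramolecular SN2 reaction, so that the O1–C5 bond forms, the γ-lactone closes and the other arm is released as the hydroxymethyl group on C4, all driven by loss of four-ring strain. The closest known reaction type is the acid-promoted isomerisation of oxetane carboxylic acids to hydroxy lactones, a case of intramolecular opening of 3-substituted oxetanes by a tethered oxygen nucleophile. The lactone ring closes in the 5-exo-tet mode at a primary carbon. The new stereocentre C4 is controlled by the existing centre C3, since the transition state that keeps the arylmethyl group on C3 anti to the arm left behind on C4 is the less crowded one and leads to the 3,4-trans lactone 16. The selectivity needed is between the two diastereotopic oxetane CH2 groups, and it is secured twice: the cis-lactone 15 from attack at the other CH2 differs from 16 only in which of two constitutionally identical CH2–O arms sits in the ring, so acid-catalysed acyl migration to the free hydroxymethyl group should turn 15 into the more stable trans isomer 16 without touching C3. High dilution should hold back intermolecular opening of the oxetane and attack by the electron-rich arene.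

Step 9
Reactants: 16 (3R,4S)-3-[4-(benzyloxy)-3-methoxybenzyl]-4-(hydroxymethyl)dihydrofuran-2(3H)-one
Product: 17 (3R,4R)-4-[4-(benzyloxy)-3-methoxybenzyl]-5-oxotetrahydrofuran-3-carbaldehyde (trans; the formyl group sits on lactone C4)
Conditions: Dess–Martin periodinane, pyridine, CH2Cl2, 0 °C to rt
Reagents that add atoms: none
Why: Dess–Martin oxidation of the primary alcohol to the aldehyde under buffered, non-basic conditions should avoid both enolisation at C4 and β-elimination of the ring carboxylate, so the trans arrangement is kept.

Step 10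
Reactants: 17 (3R,4R)-4-[4-(benzyloxy)-3-methoxybenzyl]-5-oxotetrahydrofuran-3-carbaldehyde; 18 4-bromo-1,2-dimethoxybenzene (4-bromoveratrole)
Product: 20 (3R,4R)-3-[4-(benzyloxy)-3-methoxybenzyl]-4-[(3,4-dimethoxyphenyl)(hydroxy)methyl]dihydrofuran-2(3H)-one as a mixture of C7' epimers, via 3,4-dimethoxyphenylmagnesium bromide 19 (not isolated)
Conditions: 18, Mg turnings, THF, 40 °C; then add 19 (1.15 equiv) to 17, THF, −78 °C; quench at −78 °C with pH 7 phosphate buffer
Reagents that add atoms: none
Why: Grignard addition to an aldehyde: at −78 °C the aryl magnesium reagent should add to the formyl group far faster than to the lactone carbonyl, and no facial control is asked for, because C7' is re-set in steps 11 and 12.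

Step 11
Reactants: 20 (3R,4R)-3-[4-(benzyloxy)-3-methoxybenzyl]-4-[(3,4-dimethoxyphenyl)(hydroxy)methyl]dihydrofuran-2(3H)-one (C7' epimers)
Product: 21 (3R,4R)-3-[4-(benzyloxy)-3-methoxybenzyl]-4-(3,4-dimethoxybenzoyl)dihydrofuran-2(3H)-one
Conditions: Dess–Martin periodinane, pyridine, CH2Cl2, 0 °C to rt
Reagents that add atoms: none
Why: Dess–Martin oxidation of the secondary benzylic alcohol merges both C7' epimers into one aryl ketone, and C4, now α to the ketone, already has the more stable trans arrangement, so enolisation cannot erode it.

Step 12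
Reactants: 21 (3R,4R)-3-[4-(benzyloxy)-3-methoxybenzyl]-4-(3,4-dimethoxybenzoyl)dihydrofuran-2(3H)-one
Product: 22 (3R,4R)-3-[4-(benzyloxy)-3-methoxybenzyl]-4-[(S)-(3,4-dimethoxyphenyl)(hydroxy)methyl]dihydrofuran-2(3H)-one
Conditions: (R)-2-methyl-CBS-oxazaborolidine (0.2 equiv), BH3·SMe2, THF, −20 °C; MeOH quench
Reagents that add atoms: none
Why: Corey–Bakshi–Shibata reduction: the (R)-oxazaborolidine–borane complex binds the ketone with the aryl group as the larger substituent and delivers hydride to the face that gives the (S)-carbinol, which is also the Felkin–Anh sense for hydride attack anti to C3, so catalyst and substrate should reinforce each other, and borane does not reduce the lactone at −20 °C.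

Step 13
Reactants: 22 (3R,4R)-3-[4-(benzyloxy)-3-methoxybenzyl]-4-[(S)-(3,4-dimethoxyphenyl)(hydroxy)methyl]dihydrofuran-2(3H)-one
Product: 23 (3R,4R)-4-[(S)-(3,4-dimethoxyphenyl)(hydroxy)methyl]-3-(4-hydroxy-3-methoxybenzyl)dihydrofuran-2(3H)-one (target)
Conditions: H2 (1 atm), Pd/C (palladium on carbon), EtOAc, rt; stop after one equivalent of H2
Reagents that add atoms: none
Why: Hydrogenolysis of the aryl benzyl ether on palladium in neutral ethyl acetate should be much faster than loss of the secondary benzylic hydroxyl group, which needs acid or long reaction times, so the reaction is stopped after uptake of one equivalent of hydrogen and no stereocentre is touched.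

**Compound list**

1 | oxetan-3-one | O=C1COC1 | starting material
2 | ethyl (triphenylphosphoranylidene)acetate | CCOC(=O)C=P(c1ccccc1)(c1ccccc1)c1ccccc1 | starting material
3 | ethyl 2-(oxetan-3-ylidene)acetate | CCOC(=O)C=C1COC1 | intermediate
4 | ethyl 2-(oxetan-3-yl)acetate | CCOC(=O)CC1COC1 | intermediate
5 | lithium 2-(oxetan-3-yl)acetate | [Li+].[O-]C(=O)CC1COC1 | intermediate
6 | (R)-4-benzyloxazolidin-2-one | O=C1N[C@H](Cc2ccccc2)CO1 | starting material
7 | 2-(oxetan-3-yl)acetic pivalic anhydride (formed in the flask) | CC(C)(C)C(=O)OC(=O)CC1COC1 | intermediate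
8 | (R)-4-benzyl-3-[2-(oxetan-3-yl)acetyl]oxazolidin-2-one | O=C(CC1COC1)N1C(=O)OC[C@H]1Cc1ccccc1 | intermediate
9 | (4-benzyloxy-3-methoxyphenyl)methanol | COc1cc(CO)ccc1OCc1ccccc1 | starting material
10 | 4-benzyloxy-3-methoxybenzyl bromide | COc1cc(CBr)ccc1OCc1ccccc1 | intermediate
11 | sodium Z-enolate of 8 (formed in the flask) | [Na+].[O-]/C(=C\C1COC1)N1C(=O)OC[C@H]1Cc1ccccc1 | intermediate
12 | (R)-4-benzyl-3-[(2R)-3-[4-(benzyloxy)-3-methoxyphenyl]-2-(oxetan-3-yl)propanoyl]oxazolidin-2-one | O=C([C@H](Cc1ccc(OCc2ccccc2)c(OC)c1)C1COC1)N1C(=O)OC[C@H]1Cc1ccccc1 | intermediate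
13 | (R)-3-[4-(benzyloxy)-3-methoxyphenyl]-2-(oxetan-3-yl)propaneperoxoic acid (formed in the flask) | OOC(=O)[C@H](Cc1ccc(OCc2ccccc2)c(OC)c1)C1COC1 | intermediate
14 | (R)-3-[4-(benzyloxy)-3-methoxyphenyl]-2-(oxetan-3-yl)propanoic acid | OC(=O)[C@H](Cc1ccc(OCc2ccccc2)c(OC)c1)C1COC1 | intermediate
15 | (3R,4R)-3-[4-(benzyloxy)-3-methoxybenzyl]-4-(hydroxymethyl)dihydrofuran-2(3H)-one, cis (formed in the flask) | COc1cc(C[C@H]2C(=O)OC[C@H]2CO)ccc1OCc1ccccc1 | intermediate
16 | (3R,4S)-3-[4-(benzyloxy)-3-methoxybenzyl]-4-(hydroxymethyl)dihydrofuran-2(3H)-one, trans | COc1cc(C[C@H]2C(=O)OC[C@@H]2CO)ccc1OCc1ccccc1 | intermediate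
17 | (3R,4R)-4-[4-(benzyloxy)-3-methoxybenzyl]-5-oxotetrahydrofuran-3-carbaldehyde, trans | COc1cc(C[C@H]2C(=O)OC[C@@H]2C=O)ccc1OCc1ccccc1 | intermediate
18 | 4-bromo-1,2-dimethoxybenzene | COc1ccc(Br)cc1OC | starting material
19 | 3,4-dimethoxyphenylmagnesium bromide (formed in the flask) | COc1ccc([Mg]Br)cc1OC | intermediate
20 | (3R,4R)-3-[4-(benzyloxy)-3-methoxybenzyl]-4-[(3,4-dimethoxyphenyl)(hydroxy)methyl]dihydrofuran-2(3H)-one, C7' epimers | COc1cc(C[C@H]2C(=O)OC[C@@H]2C(O)c2ccc(OC)c(OC)c2)ccc1OCc1ccccc1 | intermediate
21 | (3R,4R)-3-[4-(benzyloxy)-3-methoxybenzyl]-4-(3,4-dimethoxybenzoyl)dihydrofuran-2(3H)-one | COc1cc(C[C@H]2C(=O)OC[C@@H]2C(=O)c2ccc(OC)c(OC)c2)ccc1OCc1ccccc1 | intermediate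
22 | (3R,4R)-3-[4-(benzyloxy)-3-methoxybenzyl]-4-[(S)-(3,4-dimethoxyphenyl)(hydroxy)methyl]dihydrofuran-2(3H)-one | COc1cc(C[C@H]2C(=O)OC[C@@H]2[C@H](O)c2ccc(OC)c(OC)c2)ccc1OCc1ccccc1 | intermediate
23 | (3R,4R)-4-[(S)-(3,4-dimethoxyphenyl)(hydroxy)methyl]-3-(4-hydroxy-3-methoxybenzyl)dihydrofuran-2(3H)-one | COc1cc(C[C@H]2C(=O)OC[C@@H]2[C@H](O)c2ccc(OC)c(OC)c2)ccc1O | target

**Step count**

Total steps: 13. Longest linear sequence: 12 steps (steps 1–4 and 6–13, from oxetan-3-one); step 5 is a one-step side branch.

**Steps most likely to fail**

Step 8 (key step). The discrimination between the two oxetane CH2 groups may be incomplete and acyl migration between the two arms may be slow, so that cis- and trans-lactones fail to converge. The fallback moves the control of C4 from the ring closure to a later enolisation. It sets out from the cis-lactone 15, alone or mixed with 16. Dess–Martin oxidation (pyridine, CH2Cl2) should give the cis-aldehyde (3S,4R)-4-[4-(benzyloxy)-3-methoxybenzyl]-5-oxotetrahydrofuran-3-carbaldehyde F1, in which the C4 hydrogen is α to the formyl group. A catalytic amount of a mild amine base (Et3N, or DBU at −20 °C) in CH2Cl2 should then epimerise C4 to the more stable trans arrangement. C3 is α only to the lactone carbonyl, is far less acidic and should stay as set. The product is the trans-aldehyde 17, where the route is rejoined, and the choice of arm in the oxetane opening no longer matters.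

Step 10. The basic Grignard reagent may enolise the aldehyde, with β-elimination of the ring carboxylate as the follow-up. It may also add to the lactone carbonyl, or the new magnesium alkoxide may take over the lactone acyl group. The fallback builds the aryl ketone under neutral conditions and sets out from alcohol 16. Oxidation with TEMPO and PhI(OAc)2 in MeCN/H2O should give the acid (3R,4R)-4-[4-(benzyloxy)-3-methoxybenzyl]-5-oxotetrahydrofuran-3-carboxylic acid F2. Coupling with ethanethiol (EDC·HCl, catalytic DMAP, CH2Cl2) should give the thioester S-ethyl (3R,4R)-4-[4-(benzyloxy)-3-methoxybenzyl]-5-oxotetrahydrofuran-3-carbothioate F3. Liebeskind–Srogl coupling of F3 with purchased 3,4-dimethoxyphenylboronic acid (Pd2(dba)3, tri(2-furyl)phosphine, CuTC = Cu(O2C-2-thienyl), monovalent copper, THF, 50 °C) should give ketone 21, where the route is rejoined. Steps 9 to 11 are bypassed.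

Step 12. Hydride delivery may show poor facial selectivity if the branched C4 substituent competes with the aryl group for the role of the larger ketone substituent, or if the substrate bias runs against the catalyst. The fallback gives up reagent control and sets out from ketone 21. Reduction with NaBH4 (THF/MeOH, −40 °C) should give both carbinols, which are diastereomers and can be separated by chromatography. The (7'S)-carbinol 22 is carried on, so the route is rejoined at 22. The unwanted epimer, (3R,4R)-3-[4-(benzyloxy)-3-methoxybenzyl]-4-[(R)-(3,4-dimethoxyphenyl)(hydroxy)methyl]dihydrofuran-2(3H)-one F4, is oxidised back to 21 with Dess–Martin periodinane and passed through the reduction again.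

**Further compounds**

F1 | step 8 | (3S,4R)-4-[4-(benzyloxy)-3-methoxybenzyl]-5-oxotetrahydrofuran-3-carbaldehyde (cis) | COc1cc(C[C@H]2C(=O)OC[C@H]2C=O)ccc1OCc1ccccc1
F2 | step 10 | (3R,4R)-4-[4-(benzyloxy)-3-methoxybenzyl]-5-oxotetrahydrofuran-3-carboxylic acid | COc1cc(C[C@H]2C(=O)OC[C@@H]2C(=O)O)ccc1OCc1ccccc1
F3 | step 10 | S-ethyl (3R,4R)-4-[4-(benzyloxy)-3-methoxybenzyl]-5-oxotetrahydrofuran-3-carbothioate | COc1cc(C[C@H]2C(=O)OC[C@@H]2C(=O)SCC)ccc1OCc1ccccc1
F4 | step 12 | (3R,4R)-3-[4-(benzyloxy)-3-methoxybenzyl]-4-[(R)-(3,4-dimethoxyphenyl)(hydroxy)methyl]dihydrofuran-2(3H)-one | COc1cc(C[C@H]2C(=O)OC[C@@H]2[C@@H](O)c2ccc(OC)c(OC)c2)ccc1OCc1ccccc1
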